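With the gas held at 3.2 mM, the temperature and volume constant, the noon and summer runs differed in the charge of starting complex, and this flask took 14 mM.

| setting | noon | summer | flask |
|---|---|---|---|
| starting complex | 7 mM | 10 mM | 14 mM |
| gas | 3.2 mM (held) | 3.2 mM (held) | 3.2 mM (held) |
| remark | run made earlier | run made earlier |  |
| time |  |  | 20 h |

- noon (time / h: complex with two exchanged / %): 3.00: 0.4; 6.00: 2.2; 10.0: 4.8; 15.0: 7.2; 20.0: 10.2; 25.0: 12.9
- summer (time / h: complex with two exchanged / %): 1.33: 0; 4.00: 1.1; 6.00: 1.7; 10.0: 2.6; 15.0: 4.6; 20.0: 6.2; 25.0: 7.9

(readings scatter by 0.3 percentage points)

- what was read earlier has a scatter of 0.3 percentage points, one standard deviation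
- at the start none of the gas is in solution

- amount of complex with two exchanged at 20 h, in percent of the starting complex charged
- concentration of leaving ligand in solution at 20 h, in percent of saturation

Between the two runs the percent of complex with two exchanged at 20 h fell from 10.2% to 6.2%. From these two readings, each with a scatter of 0.3 percentage points, I read the charge exponent n = 1.40, an apparent order: the power of the charge by which that percent falls, gas and time held. Scaling the summer reading by the charge ratio to the power n, I reckoned 3.88%. No saturation was given for leaving ligand, so I reckoned nothing for it.

The forecast gave 3.8%, slightly below my figure, and 40%, taking its late slopes to suggest that “supply of the gas into solution is limiting, not the complex”.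

The flask gave 3.90% and 21.6%.

    starting complex + incoming ligand ⇌ leaving ligand + complex with one exchanged (K = 28.0, k = 270 M⁻¹ h⁻¹)
    complex with one exchanged → side product (k = 0.0240 h⁻¹)
    gas ⇌ incoming ligand, rate k3*(csat - [incoming ligand]) (kL = 0.0380 h⁻¹)
    crystals ⇌ leaving ligand, rate k4*(cs4 - [leaving ligand]) while solid is left; crystals form when [leaving ligand] > cs4 (solubility = 11.0 mM, k = 0.630 h⁻¹)
    complex with one exchanged + incoming ligand ⇌ leaving ligand + complex with two exchanged (K = 60.0, k = 2500 M⁻¹ h⁻¹)

Reckoned from the summer run to this flask, n came to 1.38. Carried from the noon reading to a neighbour flask charged with 5.6 mM and read at the same time, n gave 13.9%, and that neighbour flask stood at 13.8%. This flask had not come to rest at 20 h: 87% of the starting complex remained, and leaving ligand stood at 2.38 mM against a saturation of 11 mM, with 0 mM of crystals. At 200 h this flask held 0.984% of starting complex, 4.10% of complex with one exchanged, 40.7% of complex with two exchanged, 54.3% of side product and 8.53 mM of crystals.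

Readings and results come from a simulation on assumed constants, and the scatter is random.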